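## Retrosynthetic overview

1. The last bond made is carbinol carbon to ring A methine. A catalyst-controlled anti allylboration joins enal 11 (ring B plus the E side chain) with ring A allylboronate 21 and sets both of these stereocentres.
2. The strategy rests on ring B (C1' = CH bearing the butenyl chain, C2'/C3' = CH2, C4' = C(OH)CH3, C5' = CHBr, C6' = CH2). C1' and C4' are 1,4-related and C5' sits next to C4', so a C4'=C5' enol silane marks C5' as the only site for bromine.
3. That enol silane comes from a para-selective, enantioselective [4+2] of 2-silyloxydiene 3 with but-3-en-2-one 1. The acetyl group of the adduct already carries the methyl-bearing alkene carbon.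
4. After the cycloaddition: olefination to the E-enoate, bromination at C5' with equilibration to the equatorial bromide, methyl addition anti to bromine, then reduction and oxidation to the enal.
5. Ring A is built in a separate branch from 2,2-dimethylbut-3-enoic acid by olefination and ring-closing metathesis. Ring order: ring B (step 2), ring A (step 11), union (step 15).

Key step: step 2

Assumption: the (R)-oxazaborolidinium ion is taken to give (S)-4, and the (S)-phosphoric acid to direct the boronate to the Si face of 11, as the usual transition-state models predict; if either sense proved opposite, the enantiomeric catalyst would be used with no other change.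

## Route

Step 1
Reactants: 1 but-3-en-2-one; 2 triisopropylsilyl trifluoromethanesulfonate
Product: 3 2-(triisopropylsilyloxy)buta-1,3-diene
Conditions: Et3N, Et2O, 0 to 23 °C
Reagents that add atoms: none
Why: Soft enolisation of the methyl ketone (O-silylation by the silyl triflate, then loss of a methyl proton to the amine) is the standard way to the cross-conjugated 2-silyloxydiene.

Step 2
Reactants: 3 2-(triisopropylsilyloxy)buta-1,3-diene; 1 but-3-en-2-one
Product: 4 1-[(1S)-4-(triisopropylsilyloxy)cyclohex-3-en-1-yl]ethan-1-one
Conditions: (R)-1-(2-methylphenyl)-3,3-diphenyltetrahydro-1H,3H-pyrrolo[1,2-c][1,3,2]oxazaborole (20 mol%), (CF3SO2)2NH (18 mol%), CH2Cl2, −78 °C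
Reagents that add atoms: none
Why: Protonation of the oxazaborolidine at nitrogen makes boron strongly Lewis acidic, and it binds the carbonyl oxygen of 1 on the lone pair syn to the vinyl group, the s-trans enone being held by an α-C–H···O contact so that one π face lies against an aryl group of the catalyst. Diene 3 adds to the open face in a concerted, asynchronous normal-demand [4+2] cycloaddition; the closest known reaction type is the cationic oxazaborolidine-catalysed Diels–Alder reaction of 2-silyloxybutadienes with acrylates and enones. Ring B is closed by cycloaddition, both σ bonds being made suprafacially in one step: diene C1 (the CH2 on the silyloxy carbon, largest HOMO coefficient) to the β-carbon of 1 and diene C4 to the α-carbon. The one new stereocentre, the acetyl-bearing carbon, is set S by the catalyst alone, the (R)-catalyst being the antipode that gives (S)-cyclohex-3-enyl carbonyl adducts from acrylate-type dienophiles. The step needs para regioselectivity and a single enol silane regioisomer, and the 2-silyloxy donor secures both, leaving the C4'=C5' double bond between the future carbinol carbon and the future CHBr carbon. The low temperature and the non-nucleophilic triflimide counter-ion protect the acid-labile diene and product.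

Step 3
Reactants: 4 1-[(1S)-4-(triisopropylsilyloxy)cyclohex-3-en-1-yl]ethan-1-one; 5 triethyl phosphonoacetate
Product: 6 ethyl (2E)-3-[(1S)-4-(triisopropylsilyloxy)cyclohex-3-en-1-yl]but-2-enoate
Conditions: NaH (slightly less than 5), THF, 0 to 23 °C
Reagents that add atoms: none
Why: Horner–Wadsworth–Emmons olefination of the methyl ketone should place the bulkier ring residue trans to the ester (E, minor Z isomer removed by chromatography); the enol silane is inert to the phosphonate anion, and keeping NaH below the amount of phosphonate limits enolisation at the α-methine.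

Step 4
Reactants: 6 ethyl (2E)-3-[(1S)-4-(triisopropylsilyloxy)cyclohex-3-en-1-yl]but-2-enoate
Product: 8 ethyl (2E)-3-[(1S,3S)-3-bromo-4-oxocyclohexyl]but-2-enoate, via axial bromoketone 7 (not isolated)
Conditions: NBS, NaHCO3, THF, −78 to 0 °C; then LiBr, DMF, 23 °C; chromatography, recovered 7 resubjected to LiBr/DMF
Reagents that add atoms: N-bromosuccinimide, O=C1CCC(=O)N1Br; lithium bromide, [Li+].[Br-] (through bromide exchange the bromine of 8 may stem from either)
Why: Electrophilic α-bromination of the silyl enol ether can only occur at C5' and is expected to give mainly the axial bromide 7 by chair-like attack, after which degenerate SN2 exchange with bromide in a polar medium should equilibrate C5' towards the more polar diequatorial epimer 8 (C5' S, bromine cis to the side chain), which is separated.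

Step 5
Reactants: 8 ethyl (2E)-3-[(1S,3S)-3-bromo-4-oxocyclohexyl]but-2-enoate
Product: 9 ethyl (2E)-3-[(1S,3S,4R)-3-bromo-4-hydroxy-4-methylcyclohexyl]but-2-enoate
Conditions: MeMgBr (1.2 equiv), Et2O–CH2Cl2, −78 °C; quench with aqueous NH4Cl at −78 °C
Reagents that add atoms: methylmagnesium bromide, C[Mg]Br
Why: Grignard 1,2-addition is chemoselective for the activated α-bromoketone over the hindered β,β-disubstituted enoate at −78 °C, and methyl should enter anti to the polar C–Br bond and from the equatorial direction (Cornforth-type control, as in the addition of methyl Grignard reagents to 2-halocyclohexanones), giving equatorial methyl and axial hydroxyl cis to bromine (C4' R); the cold quench avoids semipinacol rearrangement of the magnesium alkoxide.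

Step 6
Reactants: 9 ethyl (2E)-3-[(1S,3S,4R)-3-bromo-4-hydroxy-4-methylcyclohexyl]but-2-enoate
Product: 10 (1R,2S,4S)-2-bromo-4-[(2E)-4-hydroxybut-2-en-2-yl]-1-methylcyclohexan-1-ol
Conditions: i-Bu2AlH (3.5 equiv), CH2Cl2, −78 °C; Rochelle salt work-up
Reagents that add atoms: none
Why: Hydride reduction of the enoate to the allylic alcohol with i-Bu2AlH proceeds at a temperature at which the secondary bromide and the aluminium alkoxide of the cis-bromohydrin are stable.

Step 7
Reactants: 10 (1R,2S,4S)-2-bromo-4-[(2E)-4-hydroxybut-2-en-2-yl]-1-methylcyclohexan-1-ol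
Product: 11 (2E)-3-[(1S,3S,4R)-3-bromo-4-hydroxy-4-methylcyclohexyl]but-2-enal
Conditions: activated MnO2, CH2Cl2, 23 °C
Reagents that add atoms: none
Why: Allylic oxidation with MnO2 is selective for the primary allylic alcohol, leaves the tertiary alcohol and the bromide untouched and keeps the E geometry.

Step 8
Reactants: 5 triethyl phosphonoacetate; 12 allyl bromide
Product: 13 ethyl 2-(diethoxyphosphoryl)pent-4-enoate
Conditions: NaH, THF, 0 to 23 °C
Reagents that add atoms: none
Why: C-alkylation (SN2) of the stabilised phosphonate carbanion with a reactive allylic halide gives the α-allyl phosphonate, dialkylated material being removed by distillation.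

Step 9
Reactants: 14 2,2-dimethylbut-3-enoic acid
Product: 15 2,2-dimethylbut-3-en-1-ol
Conditions: LiAlH4, Et2O, 0 °C to reflux
Reagents that add atoms: none
Why: LiAlH4 reduction of a carboxylic acid to the primary alcohol leaves the isolated vinyl group untouched.

Step 10
Reactants: 15 2,2-dimethylbut-3-en-1-ol; 13 ethyl 2-(diethoxyphosphoryl)pent-4-enoate
Product: 17 ethyl (2E)-4,4-dimethyl-2-(prop-2-en-1-yl)hexa-2,5-dienoate, via 2,2-dimethylbut-3-enal 16 (not isolated)
Conditions: (COCl)2, DMSO, Et3N, CH2Cl2, −78 to 0 °C; washed and dried solution of 16 added to 13/NaH, THF, 0 to 40 °C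
Reagents that add atoms: none
Why: Swern oxidation gives the volatile, non-enolisable aldehyde, which is used in solution in a Horner–Wadsworth–Emmons olefination that should favour the E-enoate (ester trans to the quaternary carbon), the geometry that places the allyl group cis to the vinyl-bearing carbon for ring closure.

Step 11
Reactants: 17 ethyl (2E)-4,4-dimethyl-2-(prop-2-en-1-yl)hexa-2,5-dienoate
Product: 18 ethyl 3,3-dimethylcyclohexa-1,4-diene-1-carboxylate
Conditions: RuCl2(=CHPh)(H2IMes)(PCy3) (second-generation Grubbs catalyst, 5 mol%), 1,4-benzoquinone (10 mol%), CH2Cl2 (0.01 M), 40 °C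
Reagents that add atoms: none
Why: Ring-closing metathesis between the allyl and vinyl termini closes the six-membered skipped diene with loss of ethene; the trisubstituted enoate takes no part and benzoquinone suppresses alkene migration by ruthenium hydrides.

Step 12
Reactants: 18 ethyl 3,3-dimethylcyclohexa-1,4-diene-1-carboxylate
Product: 19 (3,3-dimethylcyclohexa-1,4-dien-1-yl)methanol
Conditions: i-Bu2AlH (2.2 equiv), CH2Cl2, −78 °C; Rochelle salt work-up
Reagents that add atoms: none
Why: 1,2-Reduction of the unsaturated ester with i-Bu2AlH gives the allylic alcohol under non-basic conditions that leave the skipped diene in place.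

Step 13
Reactants: 19 (3,3-dimethylcyclohexa-1,4-dien-1-yl)methanol
Product: 20 (3,3-dimethylcyclohexa-1,4-dien-1-yl)methyl acetate
Conditions: Ac2O, pyridine, DMAP (cat.), CH2Cl2, 0 to 23 °C
Reagents that add atoms: acetic anhydride, CC(=O)OC(C)=O
Why: Nucleophile-catalysed acylation converts the primary allylic alcohol into the acetate needed for π-allyl formation.

Step 14
Reactants: 20 (3,3-dimethylcyclohexa-1,4-dien-1-yl)methyl acetate
Product: 21 2-[(3,3-dimethylcyclohexa-1,4-dien-1-yl)methyl]-4,4,5,5-tetramethyl-1,3,2-dioxaborolane
Conditions: Pd2(dba)3 (2.5 mol%), B2pin2 (1.1 equiv), DMSO, 50 °C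
Reagents that add atoms: bis(pinacolato)diboron, CC1(C)OB(OC1(C)C)B1OC(C)(C)C(C)(C)O1
Why: In this Miyaura-type borylation of an allylic acetate, oxidative addition to zerovalent palladium gives a π-allyl complex without accessible β-hydrogens, and acetate-assisted transmetalation with B2pin2 followed by reductive elimination places boron on the unhindered CH2 terminus.

Step 15
Reactants: 11 (2E)-3-[(1S,3S,4R)-3-bromo-4-hydroxy-4-methylcyclohexyl]but-2-enal; 21 2-[(3,3-dimethylcyclohexa-1,4-dien-1-yl)methyl]-4,4,5,5-tetramethyl-1,3,2-dioxaborolane
Product: 22 (1R,2E)-3-[(1S,3S,4R)-3-bromo-4-hydroxy-4-methylcyclohexyl]-1-[(1R)-2,2-dimethyl-6-methylidenecyclohex-3-en-1-yl]but-2-en-1-ol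
Conditions: (S)-3,3'-bis(2,4,6-triisopropylphenyl)-1,1'-binaphthyl-2,2'-diyl hydrogen phosphate (10 mol%), 4 Å molecular sieves, toluene, −30 to 0 °C; aqueous work-up
Reagents that add atoms: none
Why: Chiral phosphoric acid-catalysed allylboration runs through a closed chair (Zimmerman–Traxler) transition state in which the ring-fixed E geometry of the boronate gives the anti relation between carbinol and ring A methine, and the (S)-acid, hydrogen-bonded to a boronate oxygen and the formyl hydrogen, should direct attack to the Si face, setting the carbinol carbon R and the ring A methine R while the double bond moves to the exocyclic position.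

## Compound list

1 | but-3-en-2-one | CC(=O)C=C | starting material
2 | triisopropylsilyl trifluoromethanesulfonate | CC(C)[Si](OS(=O)(=O)C(F)(F)F)(C(C)C)C(C)C | starting material
3 | 2-(triisopropylsilyloxy)buta-1,3-diene | C=CC(=C)O[Si](C(C)C)(C(C)C)C(C)C | intermediate
4 | 1-[(1S)-4-(triisopropylsilyloxy)cyclohex-3-en-1-yl]ethan-1-one | CC(=O)[C@H]1CCC(O[Si](C(C)C)(C(C)C)C(C)C)=CC1 | intermediate
5 | triethyl phosphonoacetate | CCOC(=O)CP(=O)(OCC)OCC | starting material
6 | ethyl (2E)-3-[(1S)-4-(triisopropylsilyloxy)cyclohex-3-en-1-yl]but-2-enoate | CCOC(=O)/C=C(\C)[C@H]1CCC(O[Si](C(C)C)(C(C)C)C(C)C)=CC1 | intermediate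
7 | ethyl (2E)-3-[(1S,3R)-3-bromo-4-oxocyclohexyl]but-2-enoate (axial bromide, trans to the side chain) | CCOC(=O)/C=C(\C)[C@H]1CCC(=O)[C@H](Br)C1 | intermediate
8 | ethyl (2E)-3-[(1S,3S)-3-bromo-4-oxocyclohexyl]but-2-enoate (equatorial bromide, cis to the side chain) | CCOC(=O)/C=C(\C)[C@H]1CCC(=O)[C@@H](Br)C1 | intermediate
9 | ethyl (2E)-3-[(1S,3S,4R)-3-bromo-4-hydroxy-4-methylcyclohexyl]but-2-enoate | CCOC(=O)/C=C(\C)[C@H]1CC[C@@](C)(O)[C@@H](Br)C1 | intermediate
10 | (1R,2S,4S)-2-bromo-4-[(2E)-4-hydroxybut-2-en-2-yl]-1-methylcyclohexan-1-ol | OC/C=C(\C)[C@H]1CC[C@@](C)(O)[C@@H](Br)C1 | intermediate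
11 | (2E)-3-[(1S,3S,4R)-3-bromo-4-hydroxy-4-methylcyclohexyl]but-2-enal | O=C/C=C(\C)[C@H]1CC[C@@](C)(O)[C@@H](Br)C1 | intermediate
12 | allyl bromide | C=CCBr | starting material
13 | ethyl 2-(diethoxyphosphoryl)pent-4-enoate | CCOC(=O)C(CC=C)P(=O)(OCC)OCC | intermediate
14 | 2,2-dimethylbut-3-enoic acid | C=CC(C)(C)C(=O)O | starting material
15 | 2,2-dimethylbut-3-en-1-ol | C=CC(C)(C)CO | intermediate
16 | 2,2-dimethylbut-3-enal | C=CC(C)(C)C=O | intermediate
17 | ethyl (2E)-4,4-dimethyl-2-(prop-2-en-1-yl)hexa-2,5-dienoate | CCOC(=O)/C(CC=C)=C/C(C)(C)C=C | intermediate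
18 | ethyl 3,3-dimethylcyclohexa-1,4-diene-1-carboxylate | CCOC(=O)C1=CC(C)(C)C=CC1 | intermediate
19 | (3,3-dimethylcyclohexa-1,4-dien-1-yl)methanol | OCC1=CC(C)(C)C=CC1 | intermediate
20 | (3,3-dimethylcyclohexa-1,4-dien-1-yl)methyl acetate | CC(=O)OCC1=CC(C)(C)C=CC1 | intermediate
21 | 2-[(3,3-dimethylcyclohexa-1,4-dien-1-yl)methyl]-4,4,5,5-tetramethyl-1,3,2-dioxaborolane | CC1(C)C=CCC(CB2OC(C)(C)C(C)(C)O2)=C1 | intermediate
22 | (1R,2E)-3-[(1S,3S,4R)-3-bromo-4-hydroxy-4-methylcyclohexyl]-1-[(1R)-2,2-dimethyl-6-methylidenecyclohex-3-en-1-yl]but-2-en-1-ol | C=C1CC=CC(C)(C)[C@@H]1[C@H](O)/C=C(\C)[C@H]1CC[C@@](C)(O)[C@@H](Br)C1 | target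

## Step count and risks

Total steps: 15. Longest linear sequence: 8 (steps 1 to 7 and 15, from 1); the ring A branch from 14 is 7 steps (9 to 15).

Steps most likely to fail:

1. Step 4. The bromide-exchange equilibrium at C5' may not favour the equatorial bromide enough, so that the needed epimer stays the minor one and repeated recycling loses material through elimination. Fallback (kinetic protonation in place of equilibration): setting out from 7 (or the crude 7/8 mixture), Me3SiOTf and Et3N in CH2Cl2 at 0 °C should give the bromine-bearing enol silane ethyl (2E)-3-[(1S)-3-bromo-4-(trimethylsilyloxy)cyclohex-3-en-1-yl]but-2-enoate F1, in which C5' is trigonal. Bu4NF buffered with AcOH in THF at −78 °C then releases the enolate, which should be protonated on carbon from the axial direction through a chair-like transition state; bromine is left equatorial and the sequence comes back to the route at 8.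

2. Step 15. Bond formation at the γ-carbon next to the quaternary centre may be slow, so that the uncatalysed pathway competes and facial control drops, giving the other anti diastereomer. Fallback (stoichiometric reagent control with a more reactive allylborane): setting out from 19, CBr4/PPh3 in CH2Cl2 gives 1-(bromomethyl)-3,3-dimethylcyclohexa-1,4-diene F2, and magnesium in Et2O at 0 °C gives [(3,3-dimethylcyclohexa-1,4-dien-1-yl)methyl]magnesium bromide F3. Treatment with (−)-B-methoxydiisopinocampheylborane, the antipode made from (+)-α-pinene whose allyl reagents add to the Si face of aldehydes, gives B-[(3,3-dimethylcyclohexa-1,4-dien-1-yl)methyl]diisopinocampheylborane F4, with boron on the primary carbon after borotropic equilibration. Addition of 11 at −78 °C, where the aldehyde reacts far faster than the free tertiary hydroxyl, and mild oxidative work-up with NaBO3 come back to the route at 22.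

3. Step 3. Enolisation of ketone 4 towards the ring methine by the basic phosphonate anion would racemise the centre set in step 2, and E/Z control may be incomplete. Fallback (acetylide addition and Meyer–Schuster rearrangement in place of phosphonate olefination): setting out from 4, lithium ethoxyacetylide (ethoxyacetylene, n-BuLi, THF, −78 °C) should add to the ketone faster than it deprotonates it, giving 4-ethoxy-2-[(1S)-4-(triisopropylsilyloxy)cyclohex-3-en-1-yl]but-3-yn-2-ol F5 as both carbinol epimers. AuCl3 (5 mol%) with EtOH in CH2Cl2 at 23 °C rearranges it to the ethyl enoate; the E isomer is isolated and the sequence comes back to the route at 6.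

## Further compounds

F1 | step 4 | ethyl (2E)-3-[(1S)-3-bromo-4-(trimethylsilyloxy)cyclohex-3-en-1-yl]but-2-enoate | CCOC(=O)/C=C(\C)[C@H]1CCC(O[Si](C)(C)C)=C(Br)C1
F2 | step 15 | 1-(bromomethyl)-3,3-dimethylcyclohexa-1,4-diene | BrCC1=CC(C)(C)C=CC1
F3 | step 15 | [(3,3-dimethylcyclohexa-1,4-dien-1-yl)methyl]magnesium bromide | Br[Mg]CC1=CC(C)(C)C=CC1
F4 | step 15 | B-[(3,3-dimethylcyclohexa-1,4-dien-1-yl)methyl]diisopinocampheylborane (isopinocampheyl groups from (+)-α-pinene) | CC1(C)C=CCC(CB([C@@H]2C[C@@H]3C[C@H]([C@H]2C)C3(C)C)[C@@H]2C[C@@H]3C[C@H]([C@H]2C)C3(C)C)=C1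
F5 | step 3 | 4-ethoxy-2-[(1S)-4-(triisopropylsilyloxy)cyclohex-3-en-1-yl]but-3-yn-2-ol (both carbinol epimers) | CCOC#CC(C)(O)[C@H]1CCC(O[Si](C(C)C)(C(C)C)C(C)C)=CC1
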